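**Retrosynthetic overview**
1. Target 20 ⇐ 19 by removal of three TBS groups (two phenols and the oxolane 3-OH).
2. Key disconnection: the C2′–C3′ bond of the diene and the O1–C2 bond of the oxolane are cut together, 19 ⇐ (E)-alkenyl iodide 9 + acyclic alkynol 17. Forward, a Sonogashira coupling forms C2′–C3′ at the alkyne oxidation level, and the same palladium then isomerises the enyne (alkyne → allene → π-allyl) and closes the oxolane.
3. Enabling feature: oxolane C2 is both the carbon bonded to ring oxygen O1 and the allylic terminus of the C3′=C4′ alkene, and O1 sits on C5 three carbons away. The unit O1–C2–C4′=C3′ is therefore the redox isomer of a free C5–OH plus a propargylic CH2–C≡C.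
4. 9 ⇐ chloro-toluate 2 + ester 3 (C3–C4 bond by lateral lithiation, enol lactonisation, Takai iodoolefination); 17 ⇐ (S)-pent-4-en-2-ol 10 (1,3-syn iodocarbonate, epoxide, acetylide opening).
5. Ring order: the benzene ring is bought in 1; the pyranone ring of the isocoumarin is closed in step 3; the oxolane is closed last, in step 15.

Key step: step 15

Remark: the butadienyl chain is numbered C1′ (on isocoumarin C3) to C4′ (on oxolane C2); compounds 1, 3 and 10 are taken as commercially available.

Step 1
Reactants: 1 methyl 2,4-dimethoxy-6-methylbenzoate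
Product: 2 methyl 3-chloro-4,6-dimethoxy-2-methylbenzoate
Conditions: NCS (1.05 equiv), MeCN, 50 °C
Reagents that add atoms: N-chlorosuccinimide (O=C1CCC(=O)N1Cl)
Why: Electrophilic aromatic chlorination should go to C5 of 1 (ortho to the 4-methoxy and para to the 2-methoxy group), the ortho/para-activated position, rather than to C3 between the two methoxy groups.

Step 2
Reactants: 2 methyl 3-chloro-4,6-dimethoxy-2-methylbenzoate; 3 ethyl 2,2-diethoxyacetate
Product: 4 methyl 3-chloro-2-(3,3-diethoxy-2-oxopropyl)-4,6-dimethoxybenzoate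
Conditions: LDA (2.2 equiv), THF, −78 °C; then 3, −78 to −40 °C; aqueous work-up
Reagents that add atoms: none
Why: Lateral lithiation of the ortho-toluate gives a benzylic anion that undergoes Claisen-type acylation by the non-enolisable ester 3, and the product is held as its enolate, which should prevent a second addition.

Step 3
Reactants: 4 methyl 3-chloro-2-(3,3-diethoxy-2-oxopropyl)-4,6-dimethoxybenzoate
Product: 5 5-chloro-3-(diethoxymethyl)-6,8-dimethoxy-1H-isochromen-1-one
Conditions: DBU (1.2 equiv), toluene, 90 °C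
Reagents that add atoms: none
Why: Base-mediated enol lactonisation (acylation of the enolate oxygen by the ortho ester, six-membered ring) closes the pyranone ring with loss of methanol, and the acetal is stable to base.

Step 4
Reactants: 5 5-chloro-3-(diethoxymethyl)-6,8-dimethoxy-1H-isochromen-1-one
Product: 6 5-chloro-6,8-dimethoxy-1-oxo-1H-isochromene-3-carbaldehyde
Conditions: 2 M HCl, THF, 40 °C
Reagents that add atoms: water (O)
Why: Acid-catalysed acetal hydrolysis unmasks the aldehyde, while the isocoumarin lactone and the aryl methyl ethers are stable to dilute aqueous acid.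

Step 5
Reactants: 6 5-chloro-6,8-dimethoxy-1-oxo-1H-isochromene-3-carbaldehyde
Product: 7 5-chloro-3-[(E)-2-iodoethenyl]-6,8-dimethoxy-1H-isochromen-1-one
Conditions: CrCl2 (6 equiv), CHI3 (2 equiv), THF/1,4-dioxane, 0 °C to rt; aqueous work-up
Reagents that add atoms: iodoform (IC(I)I)
Why: Takai iodoolefination with the gem-dichromium reagent from CHI3/CrCl2 should give the (E)-alkenyl iodide through anti elimination of the β-oxido chromium intermediate, and lactone and aryl chloride are inert to Cr(II).

Step 6
Reactants: 7 5-chloro-3-[(E)-2-iodoethenyl]-6,8-dimethoxy-1H-isochromen-1-one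
Product: 8 5-chloro-6,8-dihydroxy-3-[(E)-2-iodoethenyl]-1H-isochromen-1-one
Conditions: BBr3 (5 equiv), CH2Cl2, −78 °C to rt; then H2O
Reagents that add atoms: none
Why: Lewis-acid ether cleavage removes both aryl methyl ethers before the acid-sensitive diene and oxolane exist, and lactone, aryl chloride and alkenyl iodide tolerate BBr3.

Step 7
Reactants: 8 5-chloro-6,8-dihydroxy-3-[(E)-2-iodoethenyl]-1H-isochromen-1-one
Product: 9 6,8-bis[(tert-butyldimethylsilyl)oxy]-5-chloro-3-[(E)-2-iodoethenyl]-1H-isochromen-1-one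
Conditions: TBSOTf (2.5 equiv), 2,6-lutidine (4 equiv), CH2Cl2, 0 °C
Reagents that add atoms: tert-butyldimethylsilyl triflate (CC(C)(C)[Si](C)(C)OS(=O)(=O)C(F)(F)F)
Why: Silylation with the silyl triflate protects both phenols (including the hydrogen-bonded 8-OH) as ethers that survive Pd/Cu catalysis and are removed by fluoride at the end.

Step 8
Reactants: 10 (S)-pent-4-en-2-ol
Product: 11 tert-butyl (S)-pent-4-en-2-yl carbonate
Conditions: Boc2O (1.3 equiv), DMAP (cat.), CH2Cl2, rt
Reagents that add atoms: di-tert-butyl dicarbonate (CC(C)(C)OC(=O)OC(=O)OC(C)(C)C)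
Why: DMAP-catalysed O-acylation installs the tert-butyl carbonate that serves as internal oxygen nucleophile in the next step and leaves the stereocentre untouched.

Step 9
Reactants: 11 tert-butyl (S)-pent-4-en-2-yl carbonate
Product: 12 (4S,6S)-4-(iodomethyl)-6-methyl-1,3-dioxan-2-one
Conditions: IBr (1.2 equiv), toluene, −85 °C
Reagents that add atoms: iodine monobromide (IBr)
Why: Iodocarbonate cyclisation: the carbonate carbonyl oxygen opens the iodonium ion in a 6-exo mode through a chair transition state with both substituents equatorial, so the existing (S) centre should set the new C–O centre 1,3-syn (4S), with loss of the tert-butyl cation.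

Step 10
Reactants: 12 (4S,6S)-4-(iodomethyl)-6-methyl-1,3-dioxan-2-one
Product: 13 (2S)-1-[(2S)-oxiran-2-yl]propan-2-ol
Conditions: K2CO3 (3 equiv), MeOH, rt
Reagents that add atoms: none
Why: Methanolysis of the cyclic carbonate frees the alkoxide next to the iodomethyl group, which closes the epoxide by intramolecular SN2 displacement without touching either C–O stereocentre.

Step 11
Reactants: 13 (2S)-1-[(2S)-oxiran-2-yl]propan-2-ol
Product: 14 (2S)-2-[(2S)-2-[(4-methoxyphenyl)methoxy]propyl]oxirane
Conditions: NaH, PMBCl, Bu4NI (cat.), THF/DMF, 0 °C to rt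
Reagents that add atoms: 4-methoxybenzyl chloride (COc1ccc(CCl)cc1)
Why: Williamson etherification protects the secondary hydroxyl as a PMB ether that is orthogonal to the silyl ether introduced later.

Step 12
Reactants: 14 (2S)-2-[(2S)-2-[(4-methoxyphenyl)methoxy]propyl]oxirane
Product: 15 (4R,6S)-6-[(4-methoxyphenyl)methoxy]hept-1-yn-4-ol
Conditions: lithium acetylide–ethylenediamine complex (3 equiv), DMSO, rt; aqueous work-up
Reagents that add atoms: lithium acetylide, ethylenediamine complex ([Li+].[C-]#C)
Why: The acetylide opens the terminal epoxide at its unsubstituted carbon (SN2), which installs the propargylic CH2–C≡CH unit and leaves the carbinol configuration unchanged.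

Step 13
Reactants: 15 (4R,6S)-6-[(4-methoxyphenyl)methoxy]hept-1-yn-4-ol
Product: 16 tert-butyl{[(4R,6S)-6-[(4-methoxyphenyl)methoxy]hept-1-yn-4-yl]oxy}dimethylsilane
Conditions: TBSCl, imidazole, DMF, rt
Reagents that add atoms: tert-butyldimethylsilyl chloride (CC(C)(C)[Si](C)(C)Cl)
Why: Standard silylation places the bulky TBS ether on the oxygen that becomes O3 of the oxolane, where it later directs the ring closure and blocks redox isomerisation.

Step 14
Reactants: 16 tert-butyl{[(4R,6S)-6-[(4-methoxyphenyl)methoxy]hept-1-yn-4-yl]oxy}dimethylsilane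
Product: 17 (2S,4R)-4-[(tert-butyldimethylsilyl)oxy]hept-6-yn-2-ol
Conditions: DDQ, CH2Cl2/pH 7 buffer, 0 °C
Reagents that add atoms: none
Why: Oxidative PMB cleavage frees the hydroxyl that becomes the ring oxygen, and the terminal alkyne and the TBS ether are unaffected.

Step 15
Reactants: 9 6,8-bis[(tert-butyldimethylsilyl)oxy]-5-chloro-3-[(E)-2-iodoethenyl]-1H-isochromen-1-one; 17 (2S,4R)-4-[(tert-butyldimethylsilyl)oxy]hept-6-yn-2-ol
Product: 19 6,8-bis[(tert-butyldimethylsilyl)oxy]-3-[(1E,3E)-4-[(2R,3S,5S)-3-[(tert-butyldimethylsilyl)oxy]-5-methyloxolan-2-yl]buta-1,3-dien-1-yl]-5-chloro-1H-isochromen-1-one, via enyne 18 (not isolated)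
Conditions: Pd(PPh3)4 (10 mol %), CuI (5 mol %), Et3N (1.5 equiv), 1,4-dioxane, 25 °C; then PhCO2H (2 equiv), 100 °C, same flask
Reagents that add atoms: none
Why: Proposed new method: Pd(0)/Cu(I) first joins the terminal alkyne carbon of 17 to the iodine-bearing alkenyl carbon of 9 (oxidative addition with retention, copper acetylide transmetalation, reductive elimination), which forms the C2′–C3′ bond and gives the conjugated (E)-enyne 18; with benzoic acid the same Pd(0) forms H–Pd–O2CPh, which hydropalladates the now conjugated alkyne, β-hydride eliminates at the propargylic CH2 to a vinylallene and re-adds to give an η3-allyl palladium spanning the future oxolane C2, C4′ and C3′. The free secondary hydroxyl then attacks the proximal allyl terminus anti to palladium in a 5-exo closure (O1–C2 bond), releasing Pd(0) and leaving the (1E,3E)-diene conjugated to the isocoumarin. The closest known reaction types are the Sonogashira coupling and the Pd(0)/benzoic acid intramolecular hydroalkoxylation of aryl alkynes bearing a hydroxyalkyl chain to 2-alkenyl tetrahydrofurans (alkyne–allene–π-allyl manifold); new is the tandem use on a 1,3-enyne made in the same flask, where the coupling itself creates the conjugation that drives the isomerisation. The new stereocentre C2 is set by the substrate: the allyl unit should close trans to the bulky C3 silyloxy group, and because C3 and C5 are already trans this places it cis to the C5 methyl (2R); reversible hydropalladation/β-elimination and re-ionisation of the dienylic ether may let the π-allyl diastereomers funnel to this isomer. The step needs O-attack at the proximal terminus (the remote termini would give 7- or 9-membered rings), no participation of the C3 oxygen (silylated, which also blocks redox isomerisation to a ketone) and E geometry at both alkenes (syn,syn-π-allyl and retention from 9).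

Step 16
Reactants: 19 6,8-bis[(tert-butyldimethylsilyl)oxy]-3-[(1E,3E)-4-[(2R,3S,5S)-3-[(tert-butyldimethylsilyl)oxy]-5-methyloxolan-2-yl]buta-1,3-dien-1-yl]-5-chloro-1H-isochromen-1-one
Product: 20 5-chloro-6,8-dihydroxy-3-[(1E,3E)-4-[(2R,3S,5S)-3-hydroxy-5-methyloxolan-2-yl]buta-1,3-dien-1-yl]-1H-isochromen-1-one
Conditions: TBAF (4 equiv), AcOH (4 equiv), THF, 0 °C to rt
Reagents that add atoms: none
Why: Buffered fluoride cleaves the two aryl and the one secondary alkyl silyl ether under conditions that should leave the diene, the dienylic ether and the lactone untouched.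

**Compound list**
1 | methyl 2,4-dimethoxy-6-methylbenzoate | COC(=O)c1c(C)cc(OC)cc1OC | starting material
2 | methyl 3-chloro-4,6-dimethoxy-2-methylbenzoate | COC(=O)c1c(C)c(Cl)c(OC)cc1OC | intermediate
3 | ethyl 2,2-diethoxyacetate | CCOC(=O)C(OCC)OCC | starting material
4 | methyl 3-chloro-2-(3,3-diethoxy-2-oxopropyl)-4,6-dimethoxybenzoate | COC(=O)c1c(CC(=O)C(OCC)OCC)c(Cl)c(OC)cc1OC | intermediate
5 | 5-chloro-3-(diethoxymethyl)-6,8-dimethoxy-1H-isochromen-1-one | CCOC(OCC)c1cc2c(Cl)c(OC)cc(OC)c2c(=O)o1 | intermediate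
6 | 5-chloro-6,8-dimethoxy-1-oxo-1H-isochromene-3-carbaldehyde | O=Cc1cc2c(Cl)c(OC)cc(OC)c2c(=O)o1 | intermediate
7 | 5-chloro-3-[(E)-2-iodoethenyl]-6,8-dimethoxy-1H-isochromen-1-one | COc1cc(OC)c2c(=O)oc(/C=C/I)cc2c1Cl | intermediate
8 | 5-chloro-6,8-dihydroxy-3-[(E)-2-iodoethenyl]-1H-isochromen-1-one | Oc1cc(O)c2c(=O)oc(/C=C/I)cc2c1Cl | intermediate
9 | 6,8-bis[(tert-butyldimethylsilyl)oxy]-5-chloro-3-[(E)-2-iodoethenyl]-1H-isochromen-1-one | CC(C)(C)[Si](C)(C)Oc1cc(O[Si](C)(C)C(C)(C)C)c2c(=O)oc(/C=C/I)cc2c1Cl | intermediate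
10 | (S)-pent-4-en-2-ol | C[C@H](O)CC=C | starting material
11 | tert-butyl (S)-pent-4-en-2-yl carbonate | C[C@H](OC(=O)OC(C)(C)C)CC=C | intermediate
12 | (4S,6S)-4-(iodomethyl)-6-methyl-1,3-dioxan-2-one | C[C@H]1C[C@@H](CI)OC(=O)O1 | intermediate
13 | (2S)-1-[(2S)-oxiran-2-yl]propan-2-ol | C[C@H](O)C[C@H]1CO1 | intermediate
14 | (2S)-2-[(2S)-2-[(4-methoxyphenyl)methoxy]propyl]oxirane | C[C@H](OCc1ccc(OC)cc1)C[C@H]1CO1 | intermediate
15 | (4R,6S)-6-[(4-methoxyphenyl)methoxy]hept-1-yn-4-ol | C[C@H](OCc1ccc(OC)cc1)C[C@H](O)CC#C | intermediate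
16 | tert-butyl{[(4R,6S)-6-[(4-methoxyphenyl)methoxy]hept-1-yn-4-yl]oxy}dimethylsilane | C[C@H](OCc1ccc(OC)cc1)C[C@H](O[Si](C)(C)C(C)(C)C)CC#C | intermediate
17 | (2S,4R)-4-[(tert-butyldimethylsilyl)oxy]hept-6-yn-2-ol | C[C@H](O)C[C@H](O[Si](C)(C)C(C)(C)C)CC#C | intermediate
18 | 6,8-bis[(tert-butyldimethylsilyl)oxy]-3-[(1E,6R,8S)-6-[(tert-butyldimethylsilyl)oxy]-8-hydroxynon-1-en-3-yn-1-yl]-5-chloro-1H-isochromen-1-one (enyne, not isolated) | C[C@H](O)C[C@H](O[Si](C)(C)C(C)(C)C)CC#C/C=C/c1cc2c(Cl)c(O[Si](C)(C)C(C)(C)C)cc(O[Si](C)(C)C(C)(C)C)c2c(=O)o1 | intermediate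
19 | 6,8-bis[(tert-butyldimethylsilyl)oxy]-3-[(1E,3E)-4-[(2R,3S,5S)-3-[(tert-butyldimethylsilyl)oxy]-5-methyloxolan-2-yl]buta-1,3-dien-1-yl]-5-chloro-1H-isochromen-1-one | C[C@H]1C[C@H](O[Si](C)(C)C(C)(C)C)[C@@H](/C=C/C=C/c2cc3c(Cl)c(O[Si](C)(C)C(C)(C)C)cc(O[Si](C)(C)C(C)(C)C)c3c(=O)o2)O1 | intermediate
20 | 5-chloro-6,8-dihydroxy-3-[(1E,3E)-4-[(2R,3S,5S)-3-hydroxy-5-methyloxolan-2-yl]buta-1,3-dien-1-yl]-1H-isochromen-1-one | C[C@H]1C[C@H](O)[C@@H](/C=C/C=C/c2cc3c(Cl)c(O)cc(O)c3c(=O)o2)O1 | target

**Step count**
Total steps: 16. Longest linear sequence: 9 steps (steps 1–7, 15, 16; the branch from 10, steps 8–14, 15, 16, is equally long).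

**Steps most likely to fail**

Step 15 (Proposed new method). After the coupling the isomerisation may stall at the enyne or drain through β-hydride elimination to trienes, and the ring closure may show poor facial selectivity at the new C2 centre. The fallback uses known chemistry and separates ring formation from fragment union; it sets out from 9 and comes back at 19. The coupling partner is built from commercial (S)-γ-valerolactone. Enolate hydroxylation (LiHMDS, then 2-(phenylsulfonyl)-3-phenyloxaziridine) anti to the methyl group should give (3S,5S)-3-hydroxy-5-methyloxolan-2-one F1. Silylation (TBSCl, imidazole) gives (3S,5S)-3-[(tert-butyldimethylsilyl)oxy]-5-methyloxolan-2-one F2. Addition of ethynylmagnesium bromide at −78 °C gives the hemiketal (3S,5S)-3-[(tert-butyldimethylsilyl)oxy]-2-ethynyl-5-methyloxolan-2-ol F3. Ionic reduction (Et3SiH, BF3·OEt2, −78 °C), with hydride delivered to the oxocarbenium ion cis to the silyloxy group, should give tert-butyl{[(2R,3S,5S)-2-ethynyl-5-methyloxolan-3-yl]oxy}dimethylsilane F4. Zirconium-catalysed hydroboration (pinacolborane, Cp2Zr(H)Cl cat., Et3N) gives the (E)-alkenylboronate tert-butyldimethyl{[(2R,3S,5S)-5-methyl-2-[(E)-2-(4,4,5,5-tetramethyl-1,3,2-dioxaborolan-2-yl)ethenyl]oxolan-3-yl]oxy}silane F5. Suzuki–Miyaura coupling of F5 with 9 (Pd(dppf)Cl2, K3PO4, THF/H2O, rt) gives 19.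

Step 2. The benzylic anion may condense with unreacted 2, or acylation by the hindered α,α-dialkoxy ester may be incomplete. The fallback closes the pyranone ring by C–H activation at the aryl carbon instead; it sets out from 3 and comes back at 5. Ester 3 is treated with dimethylsulfoxonium methylide (trimethylsulfoxonium iodide, KOtBu, THF, reflux) to give the sulfoxonium ylide 1-[dimethyl(oxo)-λ6-sulfanylidene]-3,3-diethoxypropan-2-one F6. Rh(III)-catalysed carboxylate-directed C–H alkylation/annulation of commercial 5-chloro-2,4-dimethoxybenzoic acid with F6 ([Cp*RhCl2]2, AgSbF6, NaOAc, 1,2-dichloroethane, 80 °C) occurs at the only free ortho C–H and gives 5.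

Step 5. E/Z control may erode, or the electron-poor aldehyde may undergo reductive (pinacol-type) dimerisation by Cr(II). The fallback goes through the alkyne; it sets out from 6 and comes back at 7. Ohira–Bestmann homologation (dimethyl (1-diazo-2-oxopropyl)phosphonate, K2CO3, MeOH, 0 °C) gives 5-chloro-3-ethynyl-6,8-dimethoxy-1H-isochromen-1-one F7. Hydrozirconation (Cp2Zr(H)Cl, THF, rt) followed by iodinolysis (I2, 0 °C) gives 7 with E geometry from syn addition.

**Further compounds**
F1 | step 15 | (3S,5S)-3-hydroxy-5-methyloxolan-2-one | C[C@H]1C[C@H](O)C(=O)O1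
F2 | step 15 | (3S,5S)-3-[(tert-butyldimethylsilyl)oxy]-5-methyloxolan-2-one | C[C@H]1C[C@H](O[Si](C)(C)C(C)(C)C)C(=O)O1
F3 | step 15 | (3S,5S)-3-[(tert-butyldimethylsilyl)oxy]-2-ethynyl-5-methyloxolan-2-ol (anomer mixture) | C[C@H]1C[C@H](O[Si](C)(C)C(C)(C)C)C(O)(C#C)O1
F4 | step 15 | tert-butyl{[(2R,3S,5S)-2-ethynyl-5-methyloxolan-3-yl]oxy}dimethylsilane | C[C@H]1C[C@H](O[Si](C)(C)C(C)(C)C)[C@@H](C#C)O1
F5 | step 15 | tert-butyldimethyl{[(2R,3S,5S)-5-methyl-2-[(E)-2-(4,4,5,5-tetramethyl-1,3,2-dioxaborolan-2-yl)ethenyl]oxolan-3-yl]oxy}silane | C[C@H]1C[C@H](O[Si](C)(C)C(C)(C)C)[C@@H](/C=C/B2OC(C)(C)C(C)(C)O2)O1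
F6 | step 2 | 1-[dimethyl(oxo)-λ6-sulfanylidene]-3,3-diethoxypropan-2-one | CCOC(OCC)C(=O)C=S(C)(C)=O
F7 | step 5 | 5-chloro-3-ethynyl-6,8-dimethoxy-1H-isochromen-1-one | C#Cc1cc2c(Cl)c(OC)cc(OC)c2c(=O)o1
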